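**Retrosynthetic overview**
1. Target 32 ⇐ macrocycle 29 by TES removal, C6–O methacrylation and TBDPS removal; the C2 acetate is carried from step 6.
2. Ten-membered carbocycle (formed last) ⇐ C9–C10 bond by a new macrocyclising Heck reaction of a (Z)-vinyl iodide onto the exocyclic C=C of γ-methylene butenolide 28; the ring allows only the 8E enol lactone.
3. Butenolide ring (formed second) ⇐ 2-methylfuran 24 by singlet oxygen/base, then dehydration; the purchased furan ring fixes the tetrasubstituted C7=C11 geometry and the lactone regiochemistry.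
4. C6–C7 ⇐ furyl Grignard 20 (from 3,4-dibromofuran) + aldehyde 11; C6 set by CBS reduction.
5. Aldehyde 11 ⇐ (R)-mevalonolactone (C4), propynyl ketone, Noyori transfer hydrogenation (C2), Red-Al/I2 (Z-C1=C10 vinyl iodide).

Assumption: (R)-mevalonolactone, 3,4-dibromofuran and prop-1-ynylmagnesium bromide (THF solution) are bought. Atom labels C1–C15 follow germacranolide numbering: C12 lactone C=O, C8 enol-lactone carbon, C9 =CH, C13 CH2OH, C14/C15 methyls on C10/C4.

**Step 1**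
Reactants: 1 (R)-mevalonolactone
Product: 2 (3R)-3,5-dihydroxy-N-methoxy-N,3-dimethylpentanamide
Conditions: MeNH(OMe)·HCl, i-PrMgCl, THF, −20 → 0 °C
Reagents that add atoms: N,O-dimethylhydroxylamine hydrochloride CNOC.Cl
Why: Weinreb aminolysis: the chloromagnesium amide opens the δ-lactone at the acyl C–O bond and leaves the tertiary carbinol (future C4) untouched.

**Step 2**
Reactants: 2 (3R)-3,5-dihydroxy-N-methoxy-N,3-dimethylpentanamide
Product: 3 (3R)-N-methoxy-N,3-dimethyl-3,5-bis[(triethylsilyl)oxy]pentanamide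
Conditions: TESOTf, 2,6-lutidine, CH2Cl2, −78 → 0 °C
Reagents that add atoms: triethylsilyl trifluoromethanesulfonate CC[Si](CC)(CC)OS(=O)(=O)C(F)(F)F
Why: Silyl triflate silylation reaches both the primary and the hindered tertiary hydroxyl and blocks retro-aldol cleavage of the later β-oxy ketone.

**Step 3**
Reactants: 3 (3R)-N-methoxy-N,3-dimethyl-3,5-bis[(triethylsilyl)oxy]pentanamide; 4 prop-1-yn-1-ylmagnesium bromide
Product: 5 (6R)-6-methyl-6,8-bis[(triethylsilyl)oxy]oct-2-yn-4-one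
Conditions: THF, 0 °C; aq. NH4Cl
Reagents that add atoms: none
Why: Weinreb ketone synthesis: the chelated tetrahedral intermediate prevents over-addition and delivers the ynone that carries C1, C10 and C14.

**Step 4**
Reactants: 5 (6R)-6-methyl-6,8-bis[(triethylsilyl)oxy]oct-2-yn-4-one
Product: 6 (4S,6R)-6-methyl-6,8-bis[(triethylsilyl)oxy]oct-2-yn-4-ol
Conditions: Ru[(S,S)-TsDPEN](p-cymene) (2 mol %), i-PrOH, rt
Reagents that add atoms: none
Why: Noyori asymmetric transfer hydrogenation of an alkynyl ketone: the (S,S)-catalyst sets the (S)-propargylic carbinol (C2) under catalyst control, the alkyne acting as the π-group.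

**Step 5**
Reactants: 6 (4S,6R)-6-methyl-6,8-bis[(triethylsilyl)oxy]oct-2-yn-4-ol
Product: 8 (2Z,4S,6R)-2-iodo-6-methyl-6,8-bis[(triethylsilyl)oxy]oct-2-en-4-ol, via cyclic vinylalanate 7 (not isolated)
Conditions: Red-Al, THF, 0 °C → rt; EtOAc; then I2, −78 → 0 °C
Reagents that add atoms: iodine II
Why: Alkoxide-directed trans-hydroalumination puts H on the proximal and Al on the distal alkyne carbon inside a five-membered oxa-aluminacycle, so iodinolysis with retention gives only the (Z)-vinyl iodide (C1=C10 geometry).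

**Step 6**
Reactants: 8 (2Z,4S,6R)-2-iodo-6-methyl-6,8-bis[(triethylsilyl)oxy]oct-2-en-4-ol
Product: 9 (2Z,4S,6R)-2-iodo-6-methyl-6,8-bis[(triethylsilyl)oxy]oct-2-en-4-yl acetate
Conditions: Ac2O, pyridine, DMAP (cat.), CH2Cl2, 0 °C → rt
Reagents that add atoms: acetic anhydride CC(=O)OC(C)=O
Why: DMAP-catalysed acylation of the only free hydroxyl installs the C2 acetate of the target.

**Step 7**
Reactants: 9 (2Z,4S,6R)-2-iodo-6-methyl-6,8-bis[(triethylsilyl)oxy]oct-2-en-4-yl acetate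
Product: 11 (3S,5S,6Z)-7-iodo-3-methyl-1-oxo-3-[(triethylsilyl)oxy]oct-6-en-5-yl acetate, via alkoxysulfonium chloride 10 (not isolated)
Conditions: (COCl)2, DMSO, CH2Cl2, −78 → −40 °C; Et3N, −78 → 0 °C
Reagents that add atoms: none
Why: Swern oxidation converts a primary triethylsilyl ether directly into the aldehyde (O-sulfonium formation with loss of the silyl group), while the tertiary TES ether, the acetate and the vinyl iodide are inert.

**Step 8**
Reactants: 12 3,4-dibromofuran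
Product: 14 4-bromofuran-3-carbaldehyde, via 3-bromo-4-lithiofuran 13 (not isolated)
Conditions: n-BuLi (1.0 equiv), Et2O, −78 °C; DMF, −78 °C → rt
Reagents that add atoms: N,N-dimethylformamide CN(C)C=O
Why: Bromine–lithium exchange on the symmetrical dibromide stops at mono-exchange at −78 °C, and formylation with DMF gives the aldehyde (future C13).

**Step 9**
Reactants: 14 4-bromofuran-3-carbaldehyde
Product: 15 (4-bromofuran-3-yl)methanol
Conditions: NaBH4, MeOH, 0 °C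
Reagents that add atoms: none
Why: Borohydride reduction of the aldehyde; the aryl bromide is untouched.

**Step 10**
Reactants: 15 (4-bromofuran-3-yl)methanol
Product: 16 [(4-bromofuran-3-yl)methoxy](tert-butyl)diphenylsilane
Conditions: TBDPSCl, imidazole, DMF, rt
Reagents that add atoms: tert-butyl(chloro)diphenylsilane CC(C)(C)[Si](Cl)(c1ccccc1)c1ccccc1
Why: Standard silylation; TBDPS is chosen because it must outlast the later TES removal.

**Step 11**
Reactants: 16 [(4-bromofuran-3-yl)methoxy](tert-butyl)diphenylsilane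
Product: 18 [(4-bromo-5-methylfuran-3-yl)methoxy](tert-butyl)diphenylsilane, via 2-lithiofuran 17 (not isolated)
Conditions: LDA, THF, −78 °C; MeI, −78 → 0 °C
Reagents that add atoms: iodomethane CI
Why: Directed α-lithiation: LDA removes the furan α-proton next to bromine (inductive acidification, no Br/Li exchange) and methylation installs the methyl that becomes C9.

**Step 12**
Reactants: 18 [(4-bromo-5-methylfuran-3-yl)methoxy](tert-butyl)diphenylsilane; 11 (3S,5S,6Z)-7-iodo-3-methyl-1-oxo-3-[(triethylsilyl)oxy]oct-6-en-5-yl acetate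
Product: 21 (2Z,4S,6R,8RS)-8-[4-({[tert-butyl(diphenyl)silyl]oxy}methyl)-2-methylfuran-3-yl]-8-hydroxy-2-iodo-6-methyl-6-[(triethylsilyl)oxy]oct-2-en-4-yl acetate, via furyllithium 19 (not isolated), via furylmagnesium bromide 20 (not isolated)
Conditions: 18 (1.3 equiv), n-BuLi, THF, −78 °C; MgBr2·OEt2, −78 °C; then 11, −78 → −40 °C
Reagents that add atoms: none
Why: Br/Li exchange, transmetalation to the milder Grignard reagent (spares vinyl iodide and acetate) and 1,2-addition to the aldehyde form the C6–C7 bond; C6 is formed as both epimers and set in steps 13–14.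

**Step 13**
Reactants: 21 (2Z,4S,6R,8RS)-8-[4-({[tert-butyl(diphenyl)silyl]oxy}methyl)-2-methylfuran-3-yl]-8-hydroxy-2-iodo-6-methyl-6-[(triethylsilyl)oxy]oct-2-en-4-yl acetate
Product: 22 (2Z,4S,6S)-8-[4-({[tert-butyl(diphenyl)silyl]oxy}methyl)-2-methylfuran-3-yl]-2-iodo-6-methyl-8-oxo-6-[(triethylsilyl)oxy]oct-2-en-4-yl acetate
Conditions: Dess–Martin periodinane, NaHCO3, CH2Cl2, 0 °C → rt
Reagents that add atoms: none
Why: Dess–Martin oxidation converges both carbinol epimers to the furyl ketone under buffered, non-epimerising conditions.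

**Step 14**
Reactants: 22 (2Z,4S,6S)-8-[4-({[tert-butyl(diphenyl)silyl]oxy}methyl)-2-methylfuran-3-yl]-2-iodo-6-methyl-8-oxo-6-[(triethylsilyl)oxy]oct-2-en-4-yl acetate
Product: 23 (2Z,4S,6R,8R)-8-[4-({[tert-butyl(diphenyl)silyl]oxy}methyl)-2-methylfuran-3-yl]-8-hydroxy-2-iodo-6-methyl-6-[(triethylsilyl)oxy]oct-2-en-4-yl acetate
Conditions: (S)-2-methyl-CBS-oxazaborolidine (0.3 equiv), BH3·SMe2, THF, −30 °C
Reagents that add atoms: none
Why: Corey–Bakshi–Shibata reduction: with the furyl ring as the large group the (S)-oxazaborolidine delivers hydride to give the (R)-carbinol (C6) under reagent control.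

**Step 15**
Reactants: 23 (2Z,4S,6R,8R)-8-[4-({[tert-butyl(diphenyl)silyl]oxy}methyl)-2-methylfuran-3-yl]-8-hydroxy-2-iodo-6-methyl-6-[(triethylsilyl)oxy]oct-2-en-4-yl acetate
Product: 24 (2Z,4S,6S,8R)-8-[4-({[tert-butyl(diphenyl)silyl]oxy}methyl)-2-methylfuran-3-yl]-2-iodo-6-methyl-6,8-bis[(triethylsilyl)oxy]oct-2-en-4-yl acetate
Conditions: TESOTf, 2,6-lutidine, CH2Cl2, −78 °C
Reagents that add atoms: triethylsilyl trifluoromethanesulfonate CC[Si](CC)(CC)OS(=O)(=O)C(F)(F)F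
Why: Silylation protects C6–OH through the oxidation, dehydration and Pd steps, where a free hydroxyl or a methacrylate would interfere.

**Step 16**
Reactants: 24 (2Z,4S,6S,8R)-8-[4-({[tert-butyl(diphenyl)silyl]oxy}methyl)-2-methylfuran-3-yl]-2-iodo-6-methyl-6,8-bis[(triethylsilyl)oxy]oct-2-en-4-yl acetate
Product: 26 (2Z,4S,6S,8R)-8-[4-({[tert-butyl(diphenyl)silyl]oxy}methyl)-2-hydroxy-2-methyl-5-oxo-2,5-dihydrofuran-3-yl]-2-iodo-6-methyl-6,8-bis[(triethylsilyl)oxy]oct-2-en-4-yl acetate (hemiketal epimers), via furan endoperoxide 25 (not isolated)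
Conditions: O2, hν (visible), methylene blue (cat.), i-Pr2NEt, CH2Cl2, −78 °C
Reagents that add atoms: dioxygen O=O
Why: [4+2] addition of singlet oxygen to the furan, then base-induced Kornblum–DeLaMare fragmentation; the only bridgehead hydrogen is at C12, so C12 becomes the lactone carbonyl and C8 the hemiketal without ambiguity.

**Step 17**
Reactants: 26 (2Z,4S,6S,8R)-8-[4-({[tert-butyl(diphenyl)silyl]oxy}methyl)-2-hydroxy-2-methyl-5-oxo-2,5-dihydrofuran-3-yl]-2-iodo-6-methyl-6,8-bis[(triethylsilyl)oxy]oct-2-en-4-yl acetate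
Product: 28 (2Z,4S,6S,8R)-8-[4-({[tert-butyl(diphenyl)silyl]oxy}methyl)-2-methylidene-5-oxo-2,5-dihydrofuran-3-yl]-2-iodo-6-methyl-6,8-bis[(triethylsilyl)oxy]oct-2-en-4-yl acetate, via hemiketal mesylate 27 (not isolated)
Conditions: MsCl, Et3N, CH2Cl2, −30 → 0 °C
Reagents that add atoms: none
Why: Sulfonylation of the hemiketal hydroxyl, ionisation to the acyloxocarbenium ion and loss of a C9 proton (E1-type dehydration) give the exocyclic enol lactone.

**Step 18**
Reactants: 28 (2Z,4S,6S,8R)-8-[4-({[tert-butyl(diphenyl)silyl]oxy}methyl)-2-methylidene-5-oxo-2,5-dihydrofuran-3-yl]-2-iodo-6-methyl-6,8-bis[(triethylsilyl)oxy]oct-2-en-4-yl acetate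
Product: 29 (4R,6S,8S,9Z,11E)-3-({[tert-butyl(diphenyl)silyl]oxy}methyl)-6,10-dimethyl-2-oxo-4,6-bis[(triethylsilyl)oxy]-2,4,5,6,7,8-hexahydrocyclodeca[b]furan-8-yl acetate
Conditions: Pd(OAc)2 (20 mol %), P(2-furyl)3 (40 mol %), Ag2CO3 (1.5 equiv), MeCN, 60 °C, 1 mM (slow addition)
Reagents that add atoms: none
Why: Proposed new method: a macrocyclising 10-endo intramolecular Heck reaction whose alkene partner is the exocyclic enol-lactone C=C of a γ-methylene butenolide; Pd(0) inserts into the (Z)-C10–I bond with retention, syn-carbopalladation of the 1,1-disubstituted C8=C9 bond places C10 on the unhindered and electrophilic terminal carbon C9 (vinylogous acrylate polarity), and syn-β-hydride elimination from the resulting C8 oxa-π-allyl palladium, which has β-hydrogens only on C9, restores the enol lactone in conjugation with C1=C10; the ten-membered ring can hold only the isomer with C7 and C10 cis (8E), and Ag(I) keeps the cycle cationic and suppresses Pd–H re-addition; the closest known reaction types are macrocyclic Heck cyclisations of vinyl iodides onto terminal alkenes and Heck couplings of enol esters and α-methylene lactones.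

**Step 19**
Reactants: 29 (4R,6S,8S,9Z,11E)-3-({[tert-butyl(diphenyl)silyl]oxy}methyl)-6,10-dimethyl-2-oxo-4,6-bis[(triethylsilyl)oxy]-2,4,5,6,7,8-hexahydrocyclodeca[b]furan-8-yl acetate
Product: 30 (4R,6R,8S,9Z,11E)-3-({[tert-butyl(diphenyl)silyl]oxy}methyl)-4,6-dihydroxy-6,10-dimethyl-2-oxo-2,4,5,6,7,8-hexahydrocyclodeca[b]furan-8-yl acetate
Conditions: HF·pyridine, pyridine, THF, 0 °C → rt
Reagents that add atoms: none
Why: Fluoride-mediated desilylation: both TES ethers cleave much faster than the primary TBDPS ether, and the buffered medium spares the acetate and the enol lactone.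

**Step 20**
Reactants: 30 (4R,6R,8S,9Z,11E)-3-({[tert-butyl(diphenyl)silyl]oxy}methyl)-4,6-dihydroxy-6,10-dimethyl-2-oxo-2,4,5,6,7,8-hexahydrocyclodeca[b]furan-8-yl acetate
Product: 31 (4R,6S,8S,9Z,11E)-8-(acetyloxy)-3-({[tert-butyl(diphenyl)silyl]oxy}methyl)-6-hydroxy-6,10-dimethyl-2-oxo-2,4,5,6,7,8-hexahydrocyclodeca[b]furan-4-yl 2-methylprop-2-enoate
Conditions: methacrylic anhydride, Et3N, DMAP (cat.), CH2Cl2, 0 °C
Reagents that add atoms: methacrylic anhydride C=C(C)C(=O)OC(=O)C(C)=C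
Why: DMAP-catalysed acylation is selective for the secondary C6–OH over the tertiary C4–OH, so the methacrylate goes on only after the Pd step it would disturb.

**Step 21**
Reactants: 31 (4R,6S,8S,9Z,11E)-8-(acetyloxy)-3-({[tert-butyl(diphenyl)silyl]oxy}methyl)-6-hydroxy-6,10-dimethyl-2-oxo-2,4,5,6,7,8-hexahydrocyclodeca[b]furan-4-yl 2-methylprop-2-enoate
Product: 32 (4R,6S,8S,9Z,11E)-8-(acetyloxy)-6-hydroxy-3-(hydroxymethyl)-6,10-dimethyl-2-oxo-2,4,5,6,7,8-hexahydrocyclodeca[b]furan-4-yl 2-methylprop-2-enoate (CNP0246543.1)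
Conditions: HF·pyridine, pyridine, THF, rt
Reagents that add atoms: none
Why: Fluoride-mediated desilylation of the primary TBDPS ether under mildly acidic conditions leaves both esters and the enol lactone intact and avoids acyl migration.

**Compound list**
1 | (R)-mevalonolactone, (4R)-4-hydroxy-4-methyloxan-2-one | C[C@@]1(O)CCOC(=O)C1 | starting material
2 | (3R)-3,5-dihydroxy-N-methoxy-N,3-dimethylpentanamide | OCC[C@@](C)(O)CC(=O)N(C)OC | intermediate
3 | (3R)-N-methoxy-N,3-dimethyl-3,5-bis[(triethylsilyl)oxy]pentanamide | CC[Si](CC)(CC)OCC[C@@](C)(O[Si](CC)(CC)CC)CC(=O)N(C)OC | intermediate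
4 | prop-1-yn-1-ylmagnesium bromide | CC#C[Mg]Br | starting material
5 | (6R)-6-methyl-6,8-bis[(triethylsilyl)oxy]oct-2-yn-4-one | CC[Si](CC)(CC)OCC[C@@](C)(O[Si](CC)(CC)CC)CC(=O)C#CC | intermediate
6 | (4S,6R)-6-methyl-6,8-bis[(triethylsilyl)oxy]oct-2-yn-4-ol | CC[Si](CC)(CC)OCC[C@@](C)(O[Si](CC)(CC)CC)C[C@H](O)C#CC | intermediate
7 | sodium cyclic vinylalanate from 6 (five-membered O–Al–C=C ring, two 2-methoxyethoxy ligands on Al) | CC[Si](CC)(CC)OCC[C@@](C)(O[Si](CC)(CC)CC)C[C@@H]1O[Al-](OCCOC)(OCCOC)C(C)=C1.[Na+] | intermediate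
8 | (2Z,4S,6R)-2-iodo-6-methyl-6,8-bis[(triethylsilyl)oxy]oct-2-en-4-ol | CC[Si](CC)(CC)OCC[C@@](C)(O[Si](CC)(CC)CC)C[C@H](O)/C=C(C)\I | intermediate
9 | (2Z,4S,6R)-2-iodo-6-methyl-6,8-bis[(triethylsilyl)oxy]oct-2-en-4-yl acetate | CC[Si](CC)(CC)OCC[C@@](C)(O[Si](CC)(CC)CC)C[C@H](OC(C)=O)/C=C(C)\I | intermediate
10 | alkoxydimethylsulfonium chloride at the primary oxygen of 9 (TES lost) | C[S+](C)OCC[C@@](C)(O[Si](CC)(CC)CC)C[C@H](OC(C)=O)/C=C(C)\I.[Cl-] | intermediate
11 | (3S,5S,6Z)-7-iodo-3-methyl-1-oxo-3-[(triethylsilyl)oxy]oct-6-en-5-yl acetate | O=CC[C@@](C)(O[Si](CC)(CC)CC)C[C@H](OC(C)=O)/C=C(C)\I | intermediate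
12 | 3,4-dibromofuran | Brc1cocc1Br | starting material
13 | 3-bromo-4-lithiofuran | [Li]c1cocc1Br | intermediate
14 | 4-bromofuran-3-carbaldehyde | O=Cc1cocc1Br | intermediate
15 | (4-bromofuran-3-yl)methanol | OCc1cocc1Br | intermediate
16 | [(4-bromofuran-3-yl)methoxy](tert-butyl)diphenylsilane | CC(C)(C)[Si](OCc1cocc1Br)(c1ccccc1)c1ccccc1 | intermediate
17 | [3-bromo-4-({[tert-butyl(diphenyl)silyl]oxy}methyl)furan-2-yl]lithium | [Li]c1occ(CO[Si](c2ccccc2)(c2ccccc2)C(C)(C)C)c1Br | intermediate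
18 | [(4-bromo-5-methylfuran-3-yl)methoxy](tert-butyl)diphenylsilane | Cc1occ(CO[Si](c2ccccc2)(c2ccccc2)C(C)(C)C)c1Br | intermediate
19 | [4-({[tert-butyl(diphenyl)silyl]oxy}methyl)-2-methylfuran-3-yl]lithium | Cc1occ(CO[Si](c2ccccc2)(c2ccccc2)C(C)(C)C)c1[Li] | intermediate
20 | [4-({[tert-butyl(diphenyl)silyl]oxy}methyl)-2-methylfuran-3-yl]magnesium bromide | Cc1occ(CO[Si](c2ccccc2)(c2ccccc2)C(C)(C)C)c1[Mg]Br | intermediate
21 | (2Z,4S,6R,8RS)-8-[4-({[tert-butyl(diphenyl)silyl]oxy}methyl)-2-methylfuran-3-yl]-8-hydroxy-2-iodo-6-methyl-6-[(triethylsilyl)oxy]oct-2-en-4-yl acetate | OC(c1c(C)occ1CO[Si](c1ccccc1)(c1ccccc1)C(C)(C)C)C[C@@](C)(O[Si](CC)(CC)CC)C[C@H](OC(C)=O)/C=C(C)\I | intermediate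
22 | (2Z,4S,6S)-8-[4-({[tert-butyl(diphenyl)silyl]oxy}methyl)-2-methylfuran-3-yl]-2-iodo-6-methyl-8-oxo-6-[(triethylsilyl)oxy]oct-2-en-4-yl acetate | O=C(c1c(C)occ1CO[Si](c1ccccc1)(c1ccccc1)C(C)(C)C)C[C@@](C)(O[Si](CC)(CC)CC)C[C@H](OC(C)=O)/C=C(C)\I | intermediate
23 | (2Z,4S,6R,8R)-8-[4-({[tert-butyl(diphenyl)silyl]oxy}methyl)-2-methylfuran-3-yl]-8-hydroxy-2-iodo-6-methyl-6-[(triethylsilyl)oxy]oct-2-en-4-yl acetate | O[C@@H](c1c(C)occ1CO[Si](c1ccccc1)(c1ccccc1)C(C)(C)C)C[C@@](C)(O[Si](CC)(CC)CC)C[C@H](OC(C)=O)/C=C(C)\I | intermediate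
24 | (2Z,4S,6S,8R)-8-[4-({[tert-butyl(diphenyl)silyl]oxy}methyl)-2-methylfuran-3-yl]-2-iodo-6-methyl-6,8-bis[(triethylsilyl)oxy]oct-2-en-4-yl acetate | CC[Si](CC)(CC)O[C@@H](c1c(C)occ1CO[Si](c1ccccc1)(c1ccccc1)C(C)(C)C)C[C@@](C)(O[Si](CC)(CC)CC)C[C@H](OC(C)=O)/C=C(C)\I | intermediate
25 | furan endoperoxide of 24 (2,3,7-trioxabicyclo[2.2.1]hept-5-ene; peroxide bridge between C8 and C12) | CC[Si](CC)(CC)O[C@@H](C1=C(CO[Si](c2ccccc2)(c2ccccc2)C(C)(C)C)C2OOC1(C)O2)C[C@@](C)(O[Si](CC)(CC)CC)C[C@H](OC(C)=O)/C=C(C)\I | intermediate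
26 | (2Z,4S,6S,8R)-8-[4-({[tert-butyl(diphenyl)silyl]oxy}methyl)-2-hydroxy-2-methyl-5-oxo-2,5-dihydrofuran-3-yl]-2-iodo-6-methyl-6,8-bis[(triethylsilyl)oxy]oct-2-en-4-yl acetate (hemiketal epimers) | CC[Si](CC)(CC)O[C@@H](C1=C(CO[Si](c2ccccc2)(c2ccccc2)C(C)(C)C)C(=O)OC1(C)O)C[C@@](C)(O[Si](CC)(CC)CC)C[C@H](OC(C)=O)/C=C(C)\I | intermediate
27 | hemiketal methanesulfonate of 26 | CC[Si](CC)(CC)O[C@@H](C1=C(CO[Si](c2ccccc2)(c2ccccc2)C(C)(C)C)C(=O)OC1(C)OS(C)(=O)=O)C[C@@](C)(O[Si](CC)(CC)CC)C[C@H](OC(C)=O)/C=C(C)\I | intermediate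
28 | (2Z,4S,6S,8R)-8-[4-({[tert-butyl(diphenyl)silyl]oxy}methyl)-2-methylidene-5-oxo-2,5-dihydrofuran-3-yl]-2-iodo-6-methyl-6,8-bis[(triethylsilyl)oxy]oct-2-en-4-yl acetate | CC[Si](CC)(CC)O[C@@H](C1=C(CO[Si](c2ccccc2)(c2ccccc2)C(C)(C)C)C(=O)OC1=C)C[C@@](C)(O[Si](CC)(CC)CC)C[C@H](OC(C)=O)/C=C(C)\I | intermediate
29 | (4R,6S,8S,9Z,11E)-3-({[tert-butyl(diphenyl)silyl]oxy}methyl)-6,10-dimethyl-2-oxo-4,6-bis[(triethylsilyl)oxy]-2,4,5,6,7,8-hexahydrocyclodeca[b]furan-8-yl acetate | CC[Si](CC)(CC)O[C@@H]1C[C@@](C)(O[Si](CC)(CC)CC)C[C@H](OC(C)=O)/C=C(C)\C=C2\OC(=O)C(CO[Si](c3ccccc3)(c3ccccc3)C(C)(C)C)=C21 | intermediate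
30 | (4R,6R,8S,9Z,11E)-3-({[tert-butyl(diphenyl)silyl]oxy}methyl)-4,6-dihydroxy-6,10-dimethyl-2-oxo-2,4,5,6,7,8-hexahydrocyclodeca[b]furan-8-yl acetate | O[C@@H]1C[C@@](C)(O)C[C@H](OC(C)=O)/C=C(C)\C=C2\OC(=O)C(CO[Si](c3ccccc3)(c3ccccc3)C(C)(C)C)=C21 | intermediate
31 | (4R,6S,8S,9Z,11E)-8-(acetyloxy)-3-({[tert-butyl(diphenyl)silyl]oxy}methyl)-6-hydroxy-6,10-dimethyl-2-oxo-2,4,5,6,7,8-hexahydrocyclodeca[b]furan-4-yl 2-methylprop-2-enoate | C=C(C)C(=O)O[C@@H]1C[C@@](C)(O)C[C@H](OC(C)=O)/C=C(C)\C=C2\OC(=O)C(CO[Si](c3ccccc3)(c3ccccc3)C(C)(C)C)=C21 | intermediate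
32 | (4R,6S,8S,9Z,11E)-8-(acetyloxy)-6-hydroxy-3-(hydroxymethyl)-6,10-dimethyl-2-oxo-2,4,5,6,7,8-hexahydrocyclodeca[b]furan-4-yl 2-methylprop-2-enoate (CNP0246543.1) | C=C(C)C(=O)O[C@@H]1C[C@@](C)(O)C[C@H](OC(C)=O)/C=C(C)\C=C2\OC(=O)C(CO)=C21 | target

**Totals**
Total step count: 21. Longest linear sequence: 17 steps (steps 1–7, then 12–21); the furan branch is steps 8–11.

**Three steps most likely to fail**

Step 18 (the new Heck macrocyclisation). The 10-endo closure may lose to oligomerisation or to Pd–allyl chemistry at the C2 acetate. The fallback uses known chemistry, sets out from 26 and comes back at 29. Because 26 is the ring-chain tautomer of a (Z)-γ-keto acid, MeI/K2CO3 in DMF alkylates the carboxylate and gives the open-chain methyl (Z)-keto ester F1. A Pd-catalysed intramolecular ketone α-alkenylation (Pd2(dba)3, Xantphos, K3PO4, THF, 60 °C, 2 mM) then couples the methyl-ketone enolate carbon C9 with the vinyl iodide and gives the ten-membered β,γ-unsaturated keto ester F2. CSA in toluene enol-lactonises the C8 ketone onto the cis ester with loss of methanol and gives 29, the ring again allowing only the 8E isomer. This reaction type is established for normal and bridged rings; its use for a ten-membered ring is an extension.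

Step 17 (dehydration to the γ-methylene butenolide). The lactol may resist, or the exocyclic enol lactone may polymerise. The fallback sets out from 24 and comes back at 28. The photooxygenation of 24 is run in methanol (rose bengal, −78 °C), so that methanol opens the endoperoxide at the tertiary carbon C8 and gives the methoxy hydroperoxide F3. Ac2O/pyridine dehydrates the secondary hydroperoxide to the γ-methoxy-γ-methyl butenolide (pseudo-ester) F4. TMSOTf/i-Pr2NEt (−78 → 0 °C) then eliminates methanol from this ketal (ketal-to-enol-ether elimination) and gives 28 without handling the free lactol 26.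

Step 14 (CBS reduction). The ketone is flanked by two ortho substituents and may react slowly or with low selectivity. The fallback sets out from 18 and 11 and comes back at 23. It forms C6 and its configuration in one catalytic asymmetric aryl-transfer step in place of addition, oxidation and reduction. Compound 18 is lithiated as in step 12 and transmetalated with ZnCl2 and then n-BuLi to the butyl(furyl)zinc reagent F5. The lithium salts are sequestered with TEEDA, and F5 is added to aldehyde 11 at 0 °C with 10 mol % of the MIB amino-alcohol enantiomer that gives the 8R alcohol, which is 23.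

**Further compounds**
F1 | step 18 | methyl (2Z,4R,6S,8S,9Z)-3-acetyl-8-(acetyloxy)-2-({[tert-butyl(diphenyl)silyl]oxy}methyl)-10-iodo-6-methyl-4,6-bis[(triethylsilyl)oxy]undeca-2,9-dienoate | CC[Si](CC)(CC)O[C@@H](/C(C(C)=O)=C(\CO[Si](c1ccccc1)(c1ccccc1)C(C)(C)C)C(=O)OC)C[C@@](C)(O[Si](CC)(CC)CC)C[C@H](OC(C)=O)/C=C(C)\I
F2 | step 18 | methyl (2Z)-2-[(2R,4S,6S,7Z)-6-(acetyloxy)-4,8-dimethyl-10-oxo-2,4-bis[(triethylsilyl)oxy]cyclodec-7-en-1-ylidene]-3-{[tert-butyl(diphenyl)silyl]oxy}propanoate | CC[Si](CC)(CC)O[C@@H]1C[C@@](C)(O[Si](CC)(CC)CC)C[C@H](OC(C)=O)/C=C(C)\CC(=O)/C1=C(/CO[Si](c1ccccc1)(c1ccccc1)C(C)(C)C)C(=O)OC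
F3 | step 17 | (2Z,4S,6S,8R)-8-[4-({[tert-butyl(diphenyl)silyl]oxy}methyl)-5-hydroperoxy-2-methoxy-2-methyl-2,5-dihydrofuran-3-yl]-2-iodo-6-methyl-6,8-bis[(triethylsilyl)oxy]oct-2-en-4-yl acetate | CC[Si](CC)(CC)O[C@@H](C1=C(CO[Si](c2ccccc2)(c2ccccc2)C(C)(C)C)C(OO)OC1(C)OC)C[C@@](C)(O[Si](CC)(CC)CC)C[C@H](OC(C)=O)/C=C(C)\I
F4 | step 17 | (2Z,4S,6S,8R)-8-[4-({[tert-butyl(diphenyl)silyl]oxy}methyl)-2-methoxy-2-methyl-5-oxo-2,5-dihydrofuran-3-yl]-2-iodo-6-methyl-6,8-bis[(triethylsilyl)oxy]oct-2-en-4-yl acetate | CC[Si](CC)(CC)O[C@@H](C1=C(CO[Si](c2ccccc2)(c2ccccc2)C(C)(C)C)C(=O)OC1(C)OC)C[C@@](C)(O[Si](CC)(CC)CC)C[C@H](OC(C)=O)/C=C(C)\I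
F5 | step 14 | butyl[4-({[tert-butyl(diphenyl)silyl]oxy}methyl)-2-methylfuran-3-yl]zinc | CCCC[Zn]c1c(C)occ1CO[Si](c1ccccc1)(c1ccccc1)C(C)(C)C
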